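## Structural features

The target is a (2S)-flavanone. Benzene ring A (C4a, C5 to C8, C8a) is fused along C4a–C8a to the dihydropyranone ring C (O1, C2, C3, C4), and C2 carries the 3,4-dimethoxyphenyl ring B. Ring A has no hydrogen left: C5, C6 and C7 bear methoxy groups, C8 a free hydroxyl, C8a the ring oxygen and C4a the C4 carbonyl. C2 is the only stereocentre and has no stereogenic neighbour. It is benzylic, bonded to O1 and β to the carbonyl, so a base that enolises C3 can expel the C8a phenoxide (E1cB) and the chalcone so formed re-closes without stereocontrol. Other weak points are the C8 phenol (para to the C5 methoxy group, hence easily oxidised to a quinone), the C5 methoxy group peri to the carbonyl (cleaved by chelating Lewis acids), and the C2–O1 bond (sensitive to acid and to forcing hydrogenolysis). The real difficulty is twofold: one of four contiguous oxygens on a hexasubstituted arene (O8) must end up different from the others, and the C2 configuration must survive both ring closure and the appearance of the ketone. The key step exploits the aryl ether bond O1–C8a: if it is formed at the arene carbon of an aryl bromide, the C2–O bond can exist with its configuration before ring C does. The C8 oxygen, needed anyway, directs that bromine to C8a.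

## Logic of the disconnections

15 to 14: the O8–CH2Ph bond is cut. O8 must stay masked while C4 is oxidised, because a free electron-rich phenol would not survive the oxidant. The forward step must be neutral and must spare the C2–O1 bond and the C4 ketone, which points to a benzyl ether and mild hydrogenolysis.

14 to 13 to 12: the C4 carbonyl is taken back to a carbinol and then to a silyl ether. A ketone in the ring-closure substrate would have acidic C3 hydrogens and would eliminate under base. The gain is a substrate that tolerates carbonate at about 85 °C. The demand is a non-basic oxidation after ring closure. Both C4 epimers are acceptable because they converge on 14.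

12 to 11: the O1–C8a bond is cut (key step). This opens ring C and leaves an open chain whose only controlled stereocentre is a secondary carbinol, which the bond formation does not touch. The forward step needs C–O bond formation at a bromide flanked on both sides, without β-hydride elimination. Two refinements of 11 follow from this:
- The oxygen on C3 carries a triisopropylsilyl group. A tert-butyldimethylsilyl group would sit 1,3 to the reacting alkoxide and could migrate to the less hindered C1 oxygen. The migrated isomer cannot cyclise and would be oxidised by the arylpalladium centre.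
- The palladium source is free of carboxylate, so that concerted metalation of the benzyl ring next to the bromide is not assisted.

11 to 10: the C1–H bond is cut, taking the carbinol back to an aryl ketone. This removes the only controlled stereocentre and hands its control to a catalyst. The catalyst must override the racemic silyloxy centre two atoms away.

10 to 9 to 6 + 7: the O–Si bond and then the C2–C3 bond of the propanone chain (the future C3–C4 bond) are cut by a retro-aldol. The chain splits into a ring-A aldehyde and a ring-B methyl ketone, and the C4 oxygen comes from the aldehyde. The forward step needs a preformed enolate, no dehydration (which would lose that oxygen), and silylation of a hindered carbinol.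

6 to 5 to 4 to 2 to 1: the O–benzyl bond, the C6–Br bond, the C5–O bond (through the C–B bond of 3) and the C5–Br bond are cut in turn. Existing groups dictate each position. The first bromination goes para to the 2-methoxy and ortho to the 4-methoxy group. The second goes to the only remaining C–H, ortho to the new phenol. The boron-to-oxygen exchange must tolerate the aldehyde.

## Other disconnections considered

Alternative 1: O1–C8a and C4–C4a are cut together, so ring C comes from a ring-A aryne and a three-carbon hydroxy ester that already holds C2.
- Forward step: fluoride (CsF) releases aryne A4 from the symmetrical silyl triflate A2. The alkoxide of hydroxy ester A3 adds at C8a, and the aryl anion at C4a attacks the ester to give A1.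
- In favour: two bonds, ring C and the C4 carbonyl appear at once, with no oxidation-level detour at C4. A2 is symmetrical, so only one aryne forms. The C5 methoxy and C8 silyl groups both polarise it for oxygen attack at C8a. A3 is accessible by asymmetric reduction of a β-keto ester.
- Against: a secondary alkoxide must attack the aryne carbon next to the trimethylsilyl group. The alkoxide of A3 can eliminate or fragment instead. A1 is born as a flavanone in a basic fluoride medium, where C2 can be lost by ring opening. The C8–Si bond of A1 must still become C8–OH, which for an aryltrimethylsilane means ipso-substitution followed by oxidation on a base-sensitive ketone.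
- Comparison: on convergence and longest linear sequence it is better than the chosen plan. On the way C2 is introduced it is equal, since no bond to C2 is formed in either. On keeping C2 after ring closure and on finishing C8 it is weaker, because the chosen plan closes the ring before the ketone exists and carries O8 as a benzyl ether.

Alternative 2: O1–C2 and C3–C4 are cut as a [4+2] retron.
- Forward step: a chiral phosphoric acid dehydrates hydroxybenzyl alcohol A6 to ortho-quinone methide A8, which adds styrene A7 in an inverse-demand hetero-Diels–Alder reaction to give A5.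
- In favour: ring C and the C2 stereocentre arise in one catalytic, metal-free step from two achiral partners. Regiochemistry follows from polarity.
- Against: A8 has no substituent on its methylene carbon, and A7 has no hydrogen-bond donor, so face selection rests on one contact between catalyst and quinone methide. The electron-rich A7 can oligomerise under acid. A5 has CH2 at C4, so the ketone must come from a benzylic oxidation that competes with the more activated C2–H, at the only stereocentre. A6 needs the same differentiated ring A as 6.
- Comparison: on bond economy it is better. On ring-A effort it is equal. On confidence in the stereocontrol and on the late C–H oxidation it is weaker, since the chosen plan sets C2 by a ketone reduction of well-understood sense and carries the C4 oxygen from the start.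

Alternative 3: C8–C8a is cut, and ring A is built last on a preformed ring C.
- Forward step: bromide A12 is lithiated and added to dimethyl squarate A11, and O-methylation gives cyclobutenone A10. Heating opens the four-membered ring, and the ketene carbon so formed closes onto C8a in a 6π electrocyclisation. Tautomerisation gives A9, the 2,4-cis (2S,4S) isomer.
- In favour: the whole substitution pattern of ring A is delivered in one regiospecific event. O8 emerges as the free phenol without any protecting group or aromatic substitution.
- Against: A12, an acid-labile enol ether with both ring-C stereocentres, must be made first in several steps. After A9 the C4 carbinol must be oxidised beside a free, easily oxidised C8 phenol, which probably brings a protecting group back.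
- Comparison: on regiocontrol in ring A it is better. On stereochemical security at C2 it is equal, as C2 is not involved. On step count it is about equal. On the end game it is weaker.

Key step: step 8

Assumption: the aldol centre (the future C4) is made racemic on purpose, so 11, 12 and 13 are each carried as a pair of epimers sharing the (S) configuration at the carbinol or C2 carbon; both converge on 14.

## Route

Step 1
Reactants: 1 2,3,4-trimethoxybenzaldehyde
Product: 2 5-bromo-2,3,4-trimethoxybenzaldehyde
Conditions: NBS (1.05 equiv), DMF, 0 °C → rt
Reagents that add atoms: N-bromosuccinimide, O=C1CCC(=O)N1Br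
Why: Electrophilic aromatic bromination; C5 is ortho to the 4-methoxy and para to the 2-methoxy group, whereas C6 is ortho to the deactivating formyl group, so substitution should go to C5.

Step 2
Reactants: 2 5-bromo-2,3,4-trimethoxybenzaldehyde
Product: 4 5-hydroxy-2,3,4-trimethoxybenzaldehyde, via aryl pinacol boronate 3 (not isolated)
Conditions: B2pin2, PdCl2(dppf) (3 mol %), KOAc, 1,4-dioxane, 90 °C; then NaBO3·4H2O, THF/H2O, rt
Reagents that add atoms: sodium perborate (used as NaBO3·4H2O), [Na+].[O-]OB=O, source of the phenol oxygen; bis(pinacolato)diboron, CC1(C)OB(OC1(C)C)B1OC(C)(C)C(C)(C)O1, source of the boryl group of 3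
Why: Miyaura borylation tolerates the aldehyde, and perborate then oxidises the C–B bond by 1,2-aryl shift from boron to oxygen. The new phenol is meta to the formyl group, so Dakin cleavage is not a pathway.

Step 3
Reactants: 4 5-hydroxy-2,3,4-trimethoxybenzaldehyde
Product: 5 6-bromo-5-hydroxy-2,3,4-trimethoxybenzaldehyde
Conditions: Br2 (1.0 equiv), NaOAc, AcOH, rt
Reagents that add atoms: bromine, BrBr
Why: Electrophilic bromination directed by the free phenol; C6 is ortho to the hydroxyl and is the only ring position that still bears hydrogen, the pattern known for hydroxybenzaldehydes brominated between the hydroxyl and formyl groups.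

Step 4
Reactants: 5 6-bromo-5-hydroxy-2,3,4-trimethoxybenzaldehyde
Product: 6 5-(benzyloxy)-6-bromo-2,3,4-trimethoxybenzaldehyde
Conditions: BnBr, K2CO3, DMF, rt → 50 °C
Reagents that add atoms: benzyl bromide, BrCc1ccccc1
Why: Williamson etherification of a phenoxide with a primary benzylic halide; the aldehyde has no α-hydrogen and is inert to carbonate.

Step 5
Reactants: 6 5-(benzyloxy)-6-bromo-2,3,4-trimethoxybenzaldehyde; 7 3,4-dimethoxyacetophenone
Product: 9 3-[3-(benzyloxy)-2-bromo-4,5,6-trimethoxyphenyl]-1-(3,4-dimethoxyphenyl)-3-hydroxypropan-1-one (racemic), via lithium enolate 8 (not isolated)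
Conditions: 7, LiN(SiMe3)2 (1.05 equiv), THF, −78 °C; then 6, −78 °C; AcOH quench at −78 °C
Reagents that add atoms: none
Why: Directed aldol addition of a preformed lithium enolate to a non-enolisable aldehyde; low temperature and a cold acidic quench should prevent retro-aldol and dehydration. The new carbinol centre forms racemic, which is acceptable because it becomes the C4 carbonyl.

Step 6
Reactants: 9 3-[3-(benzyloxy)-2-bromo-4,5,6-trimethoxyphenyl]-1-(3,4-dimethoxyphenyl)-3-hydroxypropan-1-one
Product: 10 3-[3-(benzyloxy)-2-bromo-4,5,6-trimethoxyphenyl]-1-(3,4-dimethoxyphenyl)-3-[(triisopropylsilyl)oxy]propan-1-one (racemic)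
Conditions: TIPSOTf (1.5 equiv), 2,6-lutidine (3 equiv), CH2Cl2, −78 °C → rt
Reagents that add atoms: triisopropylsilyl trifluoromethanesulfonate, CC(C)[Si](C(C)C)(C(C)C)OS(=O)(=O)C(F)(F)F
Why: Silyl triflate with a hindered pyridine base silylates hindered secondary alcohols without enolising the ketone or eliminating the β-hydroxy ketone. The bulky triisopropylsilyl group is chosen because it resists oxygen-to-oxygen migration in step 8.

Step 7
Reactants: 10 3-[3-(benzyloxy)-2-bromo-4,5,6-trimethoxyphenyl]-1-(3,4-dimethoxyphenyl)-3-[(triisopropylsilyl)oxy]propan-1-one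
Product: 11 (1S)-3-[3-(benzyloxy)-2-bromo-4,5,6-trimethoxyphenyl]-1-(3,4-dimethoxyphenyl)-3-[(triisopropylsilyl)oxy]propan-1-ol (both C3 epimers)
Conditions: RuCl[(S,S)-TsDPEN](p-cymene) (2 mol %), HCO2H/Et3N (5:2), CH2Cl2, 30 °C
Reagents that add atoms: none
Why: Noyori–Ikariya asymmetric transfer hydrogenation of an aryl alkyl ketone; the (S,S) catalyst should deliver hydride to the face that gives the (S)-carbinol (aryl outranks CH2, as in (S)-1-phenylethanol). The remote silyloxy centre cannot chelate and should not override the catalyst, and CO2 loss makes the reduction irreversible.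

Step 8
Reactants: 11 (1S)-3-[3-(benzyloxy)-2-bromo-4,5,6-trimethoxyphenyl]-1-(3,4-dimethoxyphenyl)-3-[(triisopropylsilyl)oxy]propan-1-ol (both C3 epimers)
Product: 12 (2S)-8-(benzyloxy)-2-(3,4-dimethoxyphenyl)-5,6,7-trimethoxy-4-[(triisopropylsilyl)oxy]chromane (both C4 epimers)
Conditions: Pd2(dba)3 (2.5 mol %), RockPhos [2-(di-tert-butylphosphino)-3-methoxy-6-methyl-2',4',6'-triisopropylbiphenyl] (7.5 mol %), Cs2CO3 (1.5 equiv), toluene, 85 °C
Reagents that add atoms: none
Why: Zerovalent palladium carrying one bulky phosphine inserts into the C8a–Br bond of 11; the C1 hydroxyl binds to the divalent arylpalladium bromide and is deprotonated by Cs2CO3 with loss of bromide, and the seven-membered oxapalladacycle (Pd, C8a, C4a, C4, C3, C2, O1) undergoes C–O reductive elimination, forming O1–C8a and returning zerovalent palladium. The closest known reaction type is the intramolecular Buchwald–Hartwig etherification of secondary alcohols with aryl bromides, which gives chromans with di-tert-butylbiarylphosphine ligands. Ring C closes in a six-membered exo mode at an sp2 carbon, with the departing bromide outside the new ring. No stereocentre is created: the bond from C2 to O1 is neither formed nor broken, so the (S) configuration from step 7 is retained, and the two C4 epimers cyclise side by side. Reductive elimination must outrun β-hydride elimination from the benzylic palladium alkoxide, and oxidative addition must succeed at a bromide flanked by the benzyloxy group and a branched benzylic carbon; the large, electron-rich ligand serves both needs. The alkoxide must stay on the C1 oxygen, which the triisopropylsilyl group secures by being too hindered for 1,3 oxygen-to-oxygen migration. Palladium must also leave the neighbouring benzyl ring alone, which the absence of carboxylate, the non-polar solvent and the moderate temperature favour, because concerted metalation is then slower than capture by the tethered alcohol.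

Step 9
Reactants: 12 (2S)-8-(benzyloxy)-2-(3,4-dimethoxyphenyl)-5,6,7-trimethoxy-4-[(triisopropylsilyl)oxy]chromane (both C4 epimers)
Product: 13 (2S)-8-(benzyloxy)-2-(3,4-dimethoxyphenyl)-5,6,7-trimethoxychroman-4-ol (both C4 epimers)
Conditions: TBAF (1.5 equiv), AcOH (1.5 equiv), THF, rt → 40 °C
Reagents that add atoms: none
Why: Fluoride cleaves the silyl ether, driven by the strength of the Si–F bond. Acetic acid keeps the medium near neutral so the electron-rich benzylic carbinol neither ionises nor eliminates, and C2 is not involved.

Step 10
Reactants: 13 (2S)-8-(benzyloxy)-2-(3,4-dimethoxyphenyl)-5,6,7-trimethoxychroman-4-ol (both C4 epimers)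
Product: 14 (2S)-8-(benzyloxy)-2-(3,4-dimethoxyphenyl)-5,6,7-trimethoxychroman-4-one
Conditions: Dess–Martin periodinane (1.3 equiv), NaHCO3, CH2Cl2, 0 °C → rt
Reagents that add atoms: none
Why: Dess–Martin oxidation of a secondary benzylic alcohol under buffered, non-basic conditions, so the new β-aryloxy ketone is not opened by E1cB and C2 keeps its configuration. Both C4 epimers converge on one ketone, and the benzyl ether shields O8 from the oxidant.

Step 11
Reactants: 14 (2S)-8-(benzyloxy)-2-(3,4-dimethoxyphenyl)-5,6,7-trimethoxychroman-4-one
Product: 15 (2S)-2-(3,4-dimethoxyphenyl)-8-hydroxy-5,6,7-trimethoxychroman-4-one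
Conditions: H2 (1 atm), 10% Pd/C, EtOAc, rt
Reagents that add atoms: none
Why: Neutral hydrogenolysis of an aryl benzyl ether; the unhindered primary benzylic C–O bond should cleave well before the C2–O1 bond or the electron-rich aryl ketone reacts, and no base is present to open ring C.

## Compound list

1 | 2,3,4-trimethoxybenzaldehyde | COc1ccc(C=O)c(OC)c1OC | starting material
2 | 5-bromo-2,3,4-trimethoxybenzaldehyde | COc1c(Br)cc(C=O)c(OC)c1OC | intermediate
3 | 2,3,4-trimethoxy-5-(4,4,5,5-tetramethyl-1,3,2-dioxaborolan-2-yl)benzaldehyde | COc1c(B2OC(C)(C)C(C)(C)O2)cc(C=O)c(OC)c1OC | intermediate (not isolated)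
4 | 5-hydroxy-2,3,4-trimethoxybenzaldehyde | COc1c(O)cc(C=O)c(OC)c1OC | intermediate
5 | 6-bromo-5-hydroxy-2,3,4-trimethoxybenzaldehyde | COc1c(O)c(Br)c(C=O)c(OC)c1OC | intermediate
6 | 5-(benzyloxy)-6-bromo-2,3,4-trimethoxybenzaldehyde | COc1c(OCc2ccccc2)c(Br)c(C=O)c(OC)c1OC | intermediate
7 | 3,4-dimethoxyacetophenone | CC(=O)c1ccc(OC)c(OC)c1 | starting material
8 | lithium 1-(3,4-dimethoxyphenyl)ethen-1-olate | C=C([O-])c1ccc(OC)c(OC)c1.[Li+] | intermediate (not isolated)
9 | 3-[3-(benzyloxy)-2-bromo-4,5,6-trimethoxyphenyl]-1-(3,4-dimethoxyphenyl)-3-hydroxypropan-1-one (racemic) | COc1ccc(C(=O)CC(O)c2c(Br)c(OCc3ccccc3)c(OC)c(OC)c2OC)cc1OC | intermediate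
10 | 3-[3-(benzyloxy)-2-bromo-4,5,6-trimethoxyphenyl]-1-(3,4-dimethoxyphenyl)-3-[(triisopropylsilyl)oxy]propan-1-one (racemic) | COc1ccc(C(=O)CC(O[Si](C(C)C)(C(C)C)C(C)C)c2c(Br)c(OCc3ccccc3)c(OC)c(OC)c2OC)cc1OC | intermediate
11 | (1S)-3-[3-(benzyloxy)-2-bromo-4,5,6-trimethoxyphenyl]-1-(3,4-dimethoxyphenyl)-3-[(triisopropylsilyl)oxy]propan-1-ol (both C3 epimers) | COc1ccc([C@@H](O)CC(O[Si](C(C)C)(C(C)C)C(C)C)c2c(Br)c(OCc3ccccc3)c(OC)c(OC)c2OC)cc1OC | intermediate
12 | (2S)-8-(benzyloxy)-2-(3,4-dimethoxyphenyl)-5,6,7-trimethoxy-4-[(triisopropylsilyl)oxy]chromane (both C4 epimers) | COc1ccc([C@@H]2CC(O[Si](C(C)C)(C(C)C)C(C)C)c3c(c(OCc4ccccc4)c(OC)c(OC)c3OC)O2)cc1OC | intermediate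
13 | (2S)-8-(benzyloxy)-2-(3,4-dimethoxyphenyl)-5,6,7-trimethoxychroman-4-ol (both C4 epimers) | COc1ccc([C@@H]2CC(O)c3c(c(OCc4ccccc4)c(OC)c(OC)c3OC)O2)cc1OC | intermediate
14 | (2S)-8-(benzyloxy)-2-(3,4-dimethoxyphenyl)-5,6,7-trimethoxychroman-4-one | COc1ccc([C@@H]2CC(=O)c3c(c(OCc4ccccc4)c(OC)c(OC)c3OC)O2)cc1OC | intermediate
15 | (2S)-2-(3,4-dimethoxyphenyl)-8-hydroxy-5,6,7-trimethoxychroman-4-one | COc1ccc([C@@H]2CC(=O)c3c(c(O)c(OC)c(OC)c3OC)O2)cc1OC | target

## Step count and least certain steps

Total step count: 11. Longest linear sequence: 11 steps (1 to 15); 7 is commercial and enters at step 5.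

Step 8 (key step). The palladium alkoxide may lose a β-hydride instead of eliminating reductively, which oxidises the carbinol and removes the bromine. Oxidative addition may also stall because the C–Br bond is flanked on both sides; palladation of the benzyl ring is a lesser risk. The fallback closes ring C at C2 instead of at the arene, by a Mitsunobu reaction. It sets out from 10:
- Reduction with the enantiomeric catalyst RuCl[(R,R)-TsDPEN](p-cymene) would give (1R)-3-[3-(benzyloxy)-2-bromo-4,5,6-trimethoxyphenyl]-1-(3,4-dimethoxyphenyl)-3-[(triisopropylsilyl)oxy]propan-1-ol F1.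
- Deprotonation (n-BuLi), bromine–lithium exchange (t-BuLi, THF, −78 °C), B(OMe)3 and then H2O2/NaOH would give (1R)-3-[3-(benzyloxy)-2-hydroxy-4,5,6-trimethoxyphenyl]-1-(3,4-dimethoxyphenyl)-3-[(triisopropylsilyl)oxy]propan-1-ol F2.
- PPh3/DIAD would close O1–C2 with inversion, turning (1R) into (2S), and the route is rejoined at 12.

Step 5. The lithium aldolate may revert (retro-aldol) or dehydrate to the enone on warming, and addition to the doubly ortho-substituted aldehyde may be slow. The fallback builds the same chain with a more nucleophilic amide enolate that cannot dehydrate as easily. It sets out from 6: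
- The lithium enolate of N-methoxy-N-methylacetamide (LiN(iPr)2, THF, −78 °C) would give 3-[3-(benzyloxy)-2-bromo-4,5,6-trimethoxyphenyl]-3-hydroxy-N-methoxy-N-methylpropanamide F3.
- TIPSOTf/2,6-lutidine would give 3-[3-(benzyloxy)-2-bromo-4,5,6-trimethoxyphenyl]-N-methoxy-N-methyl-3-[(triisopropylsilyl)oxy]propanamide F4.
- Commercial 3,4-(MeO)2C6H3MgBr (THF, 0 °C) would convert the Weinreb amide into the aryl ketone, and the route is rejoined at 10. This also moves the hindered silylation of step 6 away from a β-hydroxy ketone.

Step 7. Facial selectivity may be poor for the C3 epimer in which the silyloxy centre opposes the catalyst, and the amine may eliminate silanol from the β-silyloxy ketone. The fallback replaces metal-catalysed transfer hydrogenation by Corey–Bakshi–Shibata reduction, run cold and without amine or formic acid. From 10, (R)-2-methyl-CBS-oxazaborolidine and BH3·SMe2 (THF, −20 °C) would give 11 directly. No new compound arises.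

Step 2. The peroxide may over-oxidise the electron-rich aldehyde, or the boronate may protodeborylate before it is oxidised. The fallback masks the aldehyde and uses an aryllithium. It sets out from 2:
- HC(OMe)3 and catalytic TsOH in MeOH would give 1-bromo-5-(dimethoxymethyl)-2,3,4-trimethoxybenzene F5.
- n-BuLi (THF, −78 °C), B(OMe)3 and then H2O2/NaOH would give 5-(dimethoxymethyl)-2,3,4-trimethoxyphenol F6.
- Dilute HCl in THF would hydrolyse the acetal, and the route is rejoined at 4.

Step 11. Over-reduction is possible, either by hydrogenolytic opening of the benzylic C2–O1 bond or by reduction of the aryl ketone. The fallback removes the benzyl group without hydrogen or palladium: from 14, BCl3 with pentamethylbenzene as cation scavenger (CH2Cl2, −78 °C) would give 15 directly. The low temperature should spare the chelation-prone C5 methoxy group. No new compound arises.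

## Further compounds

F1 | step 8 | (1R)-3-[3-(benzyloxy)-2-bromo-4,5,6-trimethoxyphenyl]-1-(3,4-dimethoxyphenyl)-3-[(triisopropylsilyl)oxy]propan-1-ol (both C3 epimers) | COc1ccc([C@H](O)CC(O[Si](C(C)C)(C(C)C)C(C)C)c2c(Br)c(OCc3ccccc3)c(OC)c(OC)c2OC)cc1OC
F2 | step 8 | (1R)-3-[3-(benzyloxy)-2-hydroxy-4,5,6-trimethoxyphenyl]-1-(3,4-dimethoxyphenyl)-3-[(triisopropylsilyl)oxy]propan-1-ol (both C3 epimers) | COc1ccc([C@H](O)CC(O[Si](C(C)C)(C(C)C)C(C)C)c2c(O)c(OCc3ccccc3)c(OC)c(OC)c2OC)cc1OC
F3 | step 5 | 3-[3-(benzyloxy)-2-bromo-4,5,6-trimethoxyphenyl]-3-hydroxy-N-methoxy-N-methylpropanamide (racemic) | CON(C)C(=O)CC(O)c1c(Br)c(OCc2ccccc2)c(OC)c(OC)c1OC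
F4 | step 5 | 3-[3-(benzyloxy)-2-bromo-4,5,6-trimethoxyphenyl]-N-methoxy-N-methyl-3-[(triisopropylsilyl)oxy]propanamide (racemic) | CON(C)C(=O)CC(O[Si](C(C)C)(C(C)C)C(C)C)c1c(Br)c(OCc2ccccc2)c(OC)c(OC)c1OC
F0 | step 7 | none | none
F5 | step 2 | 1-bromo-5-(dimethoxymethyl)-2,3,4-trimethoxybenzene | COC(OC)c1cc(Br)c(OC)c(OC)c1OC
F6 | step 2 | 5-(dimethoxymethyl)-2,3,4-trimethoxyphenol | COC(OC)c1cc(O)c(OC)c(OC)c1OC
F0 | step 11 | none | none
A1 | alternative 1 | (2S)-2-(3,4-dimethoxyphenyl)-5,6,7-trimethoxy-8-(trimethylsilyl)chroman-4-one | COc1ccc([C@@H]2CC(=O)c3c(c([Si](C)(C)C)c(OC)c(OC)c3OC)O2)cc1OC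
A2 | alternative 1 | 3,4,5-trimethoxy-2,6-bis(trimethylsilyl)phenyl trifluoromethanesulfonate | COc1c(OC)c(OC)c([Si](C)(C)C)c(OS(=O)(=O)C(F)(F)F)c1[Si](C)(C)C
A3 | alternative 1 | methyl (3S)-3-(3,4-dimethoxyphenyl)-3-hydroxypropanoate | COC(=O)C[C@H](O)c1ccc(OC)c(OC)c1
A4 | alternative 1 | 3,4,5-trimethoxy-6-(trimethylsilyl)benzyne | C[Si](C)(C)C1=C(OC)C(OC)=C(OC)C#C1
A5 | alternative 2 | (2S)-8-(benzyloxy)-2-(3,4-dimethoxyphenyl)-5,6,7-trimethoxychromane | COc1ccc([C@@H]2CCc3c(c(OCc4ccccc4)c(OC)c(OC)c3OC)O2)cc1OC
A6 | alternative 2 | 2-(benzyloxy)-6-(hydroxymethyl)-3,4,5-trimethoxyphenol | COc1c(OC)c(OC)c(CO)c(O)c1OCc1ccccc1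
A7 | alternative 2 | 3,4-dimethoxystyrene | C=Cc1ccc(OC)c(OC)c1
A8 | alternative 2 | 2-(benzyloxy)-3,4,5-trimethoxy-6-methylidenecyclohexa-2,4-dien-1-one | C=C1C(OC)=C(OC)C(OC)=C(OCc2ccccc2)C1=O
A9 | alternative 3 | (2S,4S)-4-[(tert-butyldimethylsilyl)oxy]-2-(3,4-dimethoxyphenyl)-5,6,7-trimethoxychroman-8-ol (2,4-cis) | COc1ccc([C@@H]2C[C@H](O[Si](C)(C)C(C)(C)C)c3c(c(O)c(OC)c(OC)c3OC)O2)cc1OC
A10 | alternative 3 | 4-[(2S,4S)-4-[(tert-butyldimethylsilyl)oxy]-2-(3,4-dimethoxyphenyl)-3,4-dihydro-2H-pyran-5-yl]-2,3,4-trimethoxycyclobut-2-en-1-one (either configuration at the ring carbon 4) | COC1=C(OC)C(OC)(C2=CO[C@H](c3ccc(OC)c(OC)c3)C[C@@H]2O[Si](C)(C)C(C)(C)C)C1=O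
A11 | alternative 3 | dimethyl squarate (3,4-dimethoxycyclobut-3-ene-1,2-dione) | COC1=C(OC)C(=O)C1=O
A12 | alternative 3 | (2S,4S)-5-bromo-4-[(tert-butyldimethylsilyl)oxy]-2-(3,4-dimethoxyphenyl)-3,4-dihydro-2H-pyran | BrC1=CO[C@H](c2ccc(OC)c(OC)c2)C[C@@H]1O[Si](C)(C)C(C)(C)C
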